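Ring B is a cyclohex-2-enone (1H-isochromen-8-one numbering): the C8 ketone is conjugated with the C8a=C4a alkene, and the saturated half C8–C7–C6–C5 holds both stereocentres and the hindered tertiary ester. Everything rests on cutting C8–C8a and C4a–C5. In one operation, nickel-catalysed insertion of an alkyne (the future C8a=C4a) into the C8–C5 bond of a cyclobutanone closes ring B by two-carbon ring expansion. The precursor, a (2R,3S)-2-aroyloxy-2-methyl-3-silyloxycyclobutanone, already carries C6, C7 and the ester and comes from an acyloxyketene–vinyl ether [2+2] cycloaddition; its partner is a silyloxymethyl diyne with a triisopropylsilyl cap. Ring A is closed last by 6-endo hydroalkoxylation.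

Key step: step 9

Remark: benzyl 2-bromopropanoate is used as the racemate because its stereocentre is erased in the ketene; the absolute configuration enters by resolution of cyclobutanone 12. TBS = tert-butyldimethylsilyl, TIPS = triisopropylsilyl.

Step 1
Reactants: 1 methyl orsellinate (methyl 2,4-dihydroxy-6-methylbenzoate)
Product: 3 methyl 4-(benzyloxy)-2-methoxy-6-methylbenzoate, via monobenzyl ether 2 (not isolated)
Conditions: BnBr (1.05 equiv), K2CO3, DMF, rt; then MeI (3 equiv), 50 °C
Reagents that add atoms: benzyl bromide BrCc1ccccc1; iodomethane CI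
Why: Two Williamson etherifications in one flask: the free, more acidic 4-OH is benzylated first, and the 2-OH, deactivated by its hydrogen bond to the ester, is then methylated with excess MeI on warming.

Step 2
Reactants: 3 methyl 4-(benzyloxy)-2-methoxy-6-methylbenzoate
Product: 4 4-(benzyloxy)-2-methoxy-6-methylbenzoic acid
Conditions: KOH, DMSO/H2O (4:1), 90 °C; then cold 1 M HCl to pH 2
Reagents that add atoms: potassium hydroxide [K+].[OH-]
Why: Saponification of a di-ortho-substituted methyl benzoate needs poorly solvated hydroxide at elevated temperature, which the benzyl and methyl aryl ethers tolerate.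

Step 3
Reactants: 4 4-(benzyloxy)-2-methoxy-6-methylbenzoic acid; 5 benzyl 2-bromopropanoate (racemic)
Product: 6 benzyl 2-{[4-(benzyloxy)-2-methoxy-6-methylbenzoyl]oxy}propanoate (racemic)
Conditions: Cs2CO3, DMF, rt
Reagents that add atoms: none
Why: SN2 O-alkylation of the caesium carboxylate by the activated secondary α-bromo ester forms the hindered aryl ester at the alkyl carbon and so avoids attack on the shielded acyl carbon.

Step 4
Reactants: 6 benzyl 2-{[4-(benzyloxy)-2-methoxy-6-methylbenzoyl]oxy}propanoate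
Product: 7 2-[(4-hydroxy-2-methoxy-6-methylbenzoyl)oxy]propanoic acid (racemic)
Conditions: H2 (1 atm), 10% Pd/C, EtOAc, rt
Reagents that add atoms: none
Why: Hydrogenolysis removes the benzyl ester and the benzyl aryl ether together and leaves the non-benzylic aryl ester untouched.

Step 5
Reactants: 7 2-[(4-hydroxy-2-methoxy-6-methylbenzoyl)oxy]propanoic acid
Product: 8 tert-butyldimethylsilyl 2-{[4-(tert-butyldimethylsilyloxy)-2-methoxy-6-methylbenzoyl]oxy}propanoate (racemic)
Conditions: TBSCl (2.5 equiv), imidazole, DMF, rt; non-aqueous work-up (pentane), used crude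
Reagents that add atoms: tert-butyl(chloro)dimethylsilane CC(C)(C)[Si](C)(C)Cl
Why: Imidazole-mediated silylation caps the phenol for the amine- and nickel-mediated steps ahead and turns the acid into a silyl ester, the direct precursor of the acid chloride.

Step 6
Reactants: 8 tert-butyldimethylsilyl 2-{[4-(tert-butyldimethylsilyloxy)-2-methoxy-6-methylbenzoyl]oxy}propanoate; 9 tert-butyldimethyl(vinyloxy)silane
Product: 12 rac-(1R,2S)-2-(tert-butyldimethylsilyloxy)-1-methyl-4-oxocyclobutyl 4-(tert-butyldimethylsilyloxy)-2-methoxy-6-methylbenzoate, via acid chloride 10 (not isolated), via acyloxyketene 11 (not isolated)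
Conditions: (COCl)2, DMF (cat.), CH2Cl2, 0 °C to rt; concentrate; then 9 (5 equiv), Et3N (slow addition), CH2Cl2, 40 °C; minor C3 epimer removed by chromatography
Reagents that add atoms: none
Why: The Vilsmeier reagent converts the silyl ester into acid chloride 10 without free HCl, Et3N dehydrochlorinates it to the (aroyloxy)(methyl)ketene 11, and a thermal ketene–enol ether [2+2] cycloaddition joins the ketene carbonyl carbon to the CH2 terminus of 9 to give the 3-silyloxycyclobutanone; the isomer with methyl cis to OTBS (aroyloxy trans) should predominate because the oxygen substituent acts as the smaller ketene substituent and ends up away from the alkene substituent.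

Step 7
Reactants: 12 rac-(1R,2S)-2-(tert-butyldimethylsilyloxy)-1-methyl-4-oxocyclobutyl 4-(tert-butyldimethylsilyloxy)-2-methoxy-6-methylbenzoate
Product: 13 (1R,2S)-2-(tert-butyldimethylsilyloxy)-1-methyl-4-oxocyclobutyl 4-(tert-butyldimethylsilyloxy)-2-methoxy-6-methylbenzoate
Conditions: preparative SFC on amylose tris(3,5-dimethylphenylcarbamate), CO2/i-PrOH
Reagents that add atoms: none
Why: Resolution by chromatography on a chiral stationary phase, a general method for aryl ester ketones on polysaccharide carbamate phases, fixes the absolute configuration of C6 and C7 (relative configuration from step 6); the (1R,2S) enantiomer is to be identified by anomalous-dispersion X-ray analysis.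

Step 8
Reactants: 14 tert-butyldimethyl(prop-2-yn-1-yloxy)silane; 15 (bromoethynyl)triisopropylsilane
Product: 16 1-(tert-butyldimethylsilyloxy)-5-(triisopropylsilyl)penta-2,4-diyne
Conditions: CuCl (5 mol%), NH2OH·HCl (10 mol%), n-BuNH2 (30% aq.), CH2Cl2, 0 °C to rt
Reagents that add atoms: none
Why: Cadiot–Chodkiewicz coupling: the copper acetylide of 14 substitutes the bromoalkyne to give the unsymmetrical 1,3-diyne, with hydroxylamine keeping copper monovalent and so suppressing homocoupling.

Step 9
Reactants: 13 (1R,2S)-2-(tert-butyldimethylsilyloxy)-1-methyl-4-oxocyclobutyl 4-(tert-butyldimethylsilyloxy)-2-methoxy-6-methylbenzoate; 16 1-(tert-butyldimethylsilyloxy)-5-(triisopropylsilyl)penta-2,4-diyne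
Product: 17 (1R,6S)-6-(tert-butyldimethylsilyloxy)-3-[(tert-butyldimethylsilyloxy)methyl]-1-methyl-2-oxo-4-[(triisopropylsilyl)ethynyl]cyclohex-3-en-1-yl 4-(tert-butyldimethylsilyloxy)-2-methoxy-6-methylbenzoate
Conditions: Ni(cod)2 (10 mol%), PCy3 (20 mol%), toluene, 90 °C, 16 (1.5 equiv) added over 2 h
Reagents that add atoms: none
Why: Zerovalent nickel with PCy3 should couple the strained ketone of 13 with the silyloxymethyl-bearing triple bond of 16 by oxidative cyclization to a spiro oxanickelacyclopentene (C8 bonded to the future C8a, nickel on the future C4a), after which β-carbon elimination opens the four-membered ring at C8–C5 and C(sp3)–C(sp2) reductive elimination joins C5 to C4a. The closest known reaction type is the Ni(cod)2/PCy3-catalysed intermolecular insertion of internal alkynes into cyclobutanones, which gives cyclohex-2-enones. Ring B is closed by this formal [4+2] annulation, the ring-closing event being reductive elimination from a seven-membered nickelacycle. No stereocentre is formed: C6 and C7 come unchanged from 13, C7 being quaternary and C6 taking part in no bond change. Three selectivities are needed: reaction at the less hindered triple bond (the TIPS cap shields the other), nickel on the alkyne carbon that bears the conjugating alkynyl group so that CH2OTBS ends up on C8a, and migration of the CH2 carbon C5 and not of the quaternary, aroyloxy-bearing C7, which the steric demand at C7 should secure. Slow addition of 16 limits diyne oligomerization, and the moderate temperature limits β-silyloxy elimination from the alkylnickel intermediate.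

Step 10
Reactants: 17 (1R,6S)-6-(tert-butyldimethylsilyloxy)-3-[(tert-butyldimethylsilyloxy)methyl]-1-methyl-2-oxo-4-[(triisopropylsilyl)ethynyl]cyclohex-3-en-1-yl 4-(tert-butyldimethylsilyloxy)-2-methoxy-6-methylbenzoate
Product: 19 (1R,6S)-6-(tert-butyldimethylsilyloxy)-3-[(tert-butyldimethylsilyloxy)methyl]-4-ethynyl-1-methyl-2-oxocyclohex-3-en-1-yl 4-hydroxy-2-methoxy-6-methylbenzoate, via silver acetylide 18 (not isolated)
Conditions: AgF (3 equiv), MeOH/THF (1:1), rt, dark; then 1 M HCl, 0 °C, 5 min
Reagents that add atoms: none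
Why: Silver fluoride desilylation: fluoride attack at silicon, assisted by silver coordination to the triple bond, gives silver acetylide 18, which brief acid treatment protonates; methanolic fluoride also cleaves the phenolic silyl ether, which is far more fluoride-labile than the two alkyl TBS ethers, and any aryl silyl ether that survives is removed in step 12.

Step 11
Reactants: 19 (1R,6S)-6-(tert-butyldimethylsilyloxy)-3-[(tert-butyldimethylsilyloxy)methyl]-4-ethynyl-1-methyl-2-oxocyclohex-3-en-1-yl 4-hydroxy-2-methoxy-6-methylbenzoate; 20 (E)-1-bromoprop-1-ene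
Product: 21 (1R,6S)-6-(tert-butyldimethylsilyloxy)-3-[(tert-butyldimethylsilyloxy)methyl]-1-methyl-2-oxo-4-[(E)-pent-3-en-1-yn-1-yl]cyclohex-3-en-1-yl 4-hydroxy-2-methoxy-6-methylbenzoate
Conditions: Pd(PPh3)4 (5 mol%), CuI (10 mol%), Et3N, THF, rt, degassed, 20 (3 equiv)
Reagents that add atoms: none
Why: Sonogashira coupling of the terminal alkyne with the vinyl bromide proceeds with retention of the E geometry, and a tertiary amine is used so that no amine adds to the electron-poor ynenone.

Step 12
Reactants: 21 (1R,6S)-6-(tert-butyldimethylsilyloxy)-3-[(tert-butyldimethylsilyloxy)methyl]-1-methyl-2-oxo-4-[(E)-pent-3-en-1-yn-1-yl]cyclohex-3-en-1-yl 4-hydroxy-2-methoxy-6-methylbenzoate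
Product: 22 (1R,6S)-6-hydroxy-3-(hydroxymethyl)-1-methyl-2-oxo-4-[(E)-pent-3-en-1-yn-1-yl]cyclohex-3-en-1-yl 4-hydroxy-2-methoxy-6-methylbenzoate
Conditions: HF·pyridine, pyridine, THF, 0 °C to rt
Reagents that add atoms: none
Why: Buffered fluoride desilylation removes the primary allylic and the hindered secondary TBS ether without base, so the tertiary aryl ester stays in place and the C6 oxygen cannot be lost by elimination (C7 is quaternary); any pyran already formed at this stage converges in step 13.

Step 13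
Reactants: 22 (1R,6S)-6-hydroxy-3-(hydroxymethyl)-1-methyl-2-oxo-4-[(E)-pent-3-en-1-yn-1-yl]cyclohex-3-en-1-yl 4-hydroxy-2-methoxy-6-methylbenzoate
Product: 23 (6S,7R)-6-hydroxy-7-methyl-8-oxo-3-[(E)-prop-1-en-1-yl]-5,6,7,8-tetrahydro-1H-isochromen-7-yl 4-hydroxy-2-methoxy-6-methylbenzoate
Conditions: Ph3PAuNTf2 (5 mol%), CH2Cl2/THF (10:1), rt
Reagents that add atoms: none
Why: Gold-catalysed 6-endo-dig hydroalkoxylation (cycloisomerization): monovalent gold activates the triple bond and the C1 hydroxyl attacks the distal alkyne carbon C3, which bears the donor propenyl group and lies away from the electron-poor enone carbon C4a, closing ring A as the 1H-pyran after protodeauration without touching the E-propenyl group or the stereocentres.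

Compound list
1 | methyl orsellinate (methyl 2,4-dihydroxy-6-methylbenzoate) | COC(=O)c1c(C)cc(O)cc1O | starting material
2 | methyl 4-(benzyloxy)-2-hydroxy-6-methylbenzoate | COC(=O)c1c(C)cc(OCc2ccccc2)cc1O | intermediate
3 | methyl 4-(benzyloxy)-2-methoxy-6-methylbenzoate | COC(=O)c1c(C)cc(OCc2ccccc2)cc1OC | intermediate
4 | 4-(benzyloxy)-2-methoxy-6-methylbenzoic acid | Cc1cc(OCc2ccccc2)cc(OC)c1C(=O)O | intermediate
5 | benzyl 2-bromopropanoate (racemic) | CC(Br)C(=O)OCc1ccccc1 | starting material
6 | benzyl 2-{[4-(benzyloxy)-2-methoxy-6-methylbenzoyl]oxy}propanoate (racemic) | CC(OC(=O)c1c(C)cc(OCc2ccccc2)cc1OC)C(=O)OCc1ccccc1 | intermediate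
7 | 2-[(4-hydroxy-2-methoxy-6-methylbenzoyl)oxy]propanoic acid (racemic) | CC(OC(=O)c1c(C)cc(O)cc1OC)C(=O)O | intermediate
8 | tert-butyldimethylsilyl 2-{[4-(tert-butyldimethylsilyloxy)-2-methoxy-6-methylbenzoyl]oxy}propanoate (racemic) | CC(OC(=O)c1c(C)cc(O[Si](C)(C)C(C)(C)C)cc1OC)C(=O)O[Si](C)(C)C(C)(C)C | intermediate
9 | tert-butyldimethyl(vinyloxy)silane | C=CO[Si](C)(C)C(C)(C)C | starting material
10 | 2-{[4-(tert-butyldimethylsilyloxy)-2-methoxy-6-methylbenzoyl]oxy}propanoyl chloride (racemic) | CC(OC(=O)c1c(C)cc(O[Si](C)(C)C(C)(C)C)cc1OC)C(Cl)=O | intermediate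
11 | 1-oxoprop-1-en-2-yl 4-(tert-butyldimethylsilyloxy)-2-methoxy-6-methylbenzoate, the (aroyloxy)(methyl)ketene | CC(OC(=O)c1c(C)cc(O[Si](C)(C)C(C)(C)C)cc1OC)=C=O | intermediate
12 | rac-(1R,2S)-2-(tert-butyldimethylsilyloxy)-1-methyl-4-oxocyclobutyl 4-(tert-butyldimethylsilyloxy)-2-methoxy-6-methylbenzoate (racemate; methyl cis to OTBS, aroyloxy trans) | O=C1[C@](C)(OC(=O)c2c(C)cc(O[Si](C)(C)C(C)(C)C)cc2OC)[C@@H](O[Si](C)(C)C(C)(C)C)C1.O=C1[C@@](C)(OC(=O)c2c(C)cc(O[Si](C)(C)C(C)(C)C)cc2OC)[C@H](O[Si](C)(C)C(C)(C)C)C1 | intermediate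
13 | (1R,2S)-2-(tert-butyldimethylsilyloxy)-1-methyl-4-oxocyclobutyl 4-(tert-butyldimethylsilyloxy)-2-methoxy-6-methylbenzoate, i.e. the (2R,3S)-2-aroyloxy-2-methyl-3-silyloxycyclobutanone | O=C1[C@](C)(OC(=O)c2c(C)cc(O[Si](C)(C)C(C)(C)C)cc2OC)[C@@H](O[Si](C)(C)C(C)(C)C)C1 | intermediate
14 | tert-butyldimethyl(prop-2-yn-1-yloxy)silane | C#CCO[Si](C)(C)C(C)(C)C | starting material
15 | (bromoethynyl)triisopropylsilane | CC(C)[Si](C#CBr)(C(C)C)C(C)C | starting material
16 | 1-(tert-butyldimethylsilyloxy)-5-(triisopropylsilyl)penta-2,4-diyne | CC(C)(C)[Si](C)(C)OCC#CC#C[Si](C(C)C)(C(C)C)C(C)C | intermediate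
17 | (1R,6S)-6-(tert-butyldimethylsilyloxy)-3-[(tert-butyldimethylsilyloxy)methyl]-1-methyl-2-oxo-4-[(triisopropylsilyl)ethynyl]cyclohex-3-en-1-yl 4-(tert-butyldimethylsilyloxy)-2-methoxy-6-methylbenzoate | O=C1[C@](C)(OC(=O)c2c(C)cc(O[Si](C)(C)C(C)(C)C)cc2OC)[C@@H](O[Si](C)(C)C(C)(C)C)CC(C#C[Si](C(C)C)(C(C)C)C(C)C)=C1CO[Si](C)(C)C(C)(C)C | intermediate
18 | silver acetylide of 19 (silver on the terminal alkyne carbon) | O=C1[C@](C)(OC(=O)c2c(C)cc(O)cc2OC)[C@@H](O[Si](C)(C)C(C)(C)C)CC(C#C[Ag])=C1CO[Si](C)(C)C(C)(C)C | intermediate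
19 | (1R,6S)-6-(tert-butyldimethylsilyloxy)-3-[(tert-butyldimethylsilyloxy)methyl]-4-ethynyl-1-methyl-2-oxocyclohex-3-en-1-yl 4-hydroxy-2-methoxy-6-methylbenzoate | O=C1[C@](C)(OC(=O)c2c(C)cc(O)cc2OC)[C@@H](O[Si](C)(C)C(C)(C)C)CC(C#C)=C1CO[Si](C)(C)C(C)(C)C | intermediate
20 | (E)-1-bromoprop-1-ene | C/C=C/Br | starting material
21 | (1R,6S)-6-(tert-butyldimethylsilyloxy)-3-[(tert-butyldimethylsilyloxy)methyl]-1-methyl-2-oxo-4-[(E)-pent-3-en-1-yn-1-yl]cyclohex-3-en-1-yl 4-hydroxy-2-methoxy-6-methylbenzoate | O=C1[C@](C)(OC(=O)c2c(C)cc(O)cc2OC)[C@@H](O[Si](C)(C)C(C)(C)C)CC(C#C/C=C/C)=C1CO[Si](C)(C)C(C)(C)C | intermediate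
22 | (1R,6S)-6-hydroxy-3-(hydroxymethyl)-1-methyl-2-oxo-4-[(E)-pent-3-en-1-yn-1-yl]cyclohex-3-en-1-yl 4-hydroxy-2-methoxy-6-methylbenzoate | O=C1[C@](C)(OC(=O)c2c(C)cc(O)cc2OC)[C@@H](O)CC(C#C/C=C/C)=C1CO | intermediate
23 | (6S,7R)-6-hydroxy-7-methyl-8-oxo-3-[(E)-prop-1-en-1-yl]-5,6,7,8-tetrahydro-1H-isochromen-7-yl 4-hydroxy-2-methoxy-6-methylbenzoate | C/C=C/C1=CC2=C(CO1)C(=O)[C@](C)(OC(=O)c1c(C)cc(O)cc1OC)[C@@H](O)C2 | target

Total step count: 13. Longest linear sequence: 12 (steps 1–7 and 9–13; step 8 is the one-step side branch).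

Steps most likely to fail

1. Step 9. What may go wrong: β-silyloxy elimination from the alkylnickel intermediate, insertion of nickel into the C7–O bond of the α-acyloxy ketone, or oligomerization of the diyne before the hindered ketone enters the cycle. The fallback sets out from 13 and 16 and comes back at 17. It separates the oxidative coupling from the C–C cleavage and makes the first one stoichiometric at low temperature. Ti(O-i-Pr)4 with 2 i-PrMgCl at −50 °C (divalent titanium) would turn 16 into the alkyne–titanium complex F1, which adds to the ketone of 13 to give the oxatitanacyclopentene F2, the same type of metallacycle as in the nickel cycle. Iodine then gives the (Z)-iodoalkenyl cyclobutanol F3. Pd(OAc)2/PPh3 with Cs2CO3 in toluene at 80 °C (zerovalent palladium formed in the flask) would insert into the C–I bond, bind the tertiary alkoxide, open the ring by β-carbon elimination of the CH2 arm and close ring B by reductive elimination, giving 17.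

2. Step 6. What may go wrong: dimerization of the ketene or C-acylation of the enol ether outrunning the cycloaddition, or an unfavourable ratio of C3 epimers. The fallback sets out from 10 and comes back at 12. It replaces the ketene by a keteniminium ion, which is more electrophilic and does not dimerize (keteniminium [2+2] cycloaddition). Acid chloride 10 and dimethylamine give the dimethylamide F4. Tf2O with 2,6-di-tert-butylpyridine in CH2Cl2 converts it into the keteniminium triflate F5, which adds 9 to give the cyclobutaniminium triflate F6, and aqueous NaHCO3 hydrolyses this to 12.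

3. Step 13. What may go wrong: 5-exo-dig attack at the proximal alkyne carbon, which would give an alkylidene dihydrofuran in place of the pyran. The fallback sets out from 22 and comes back at 23. It changes the oxygen nucleophile from the alcohol to a carbonyl group, for which only six-membered closure leads to an aromatic cation. MnO2 in CH2Cl2 oxidizes the primary allylic alcohol of 22 selectively to the enal F7. Au(OAc)3 (trivalent gold, 5 mol%) with trifluoroacetic acid in ClCH2CH2Cl cyclizes the ynenal to the pyrylium trifluoroacetate F8, and Et3SiH delivers hydride to the unsubstituted C1, giving 23.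

Further compounds
F1 | step 9 | diisopropoxytitanium complex of 16 at the silyloxymethyl-substituted triple bond (titanacyclopropene) | CC(C)O[Ti]1(OC(C)C)C(CO[Si](C)(C)C(C)(C)C)=C1C#C[Si](C(C)C)(C(C)C)C(C)C
F2 | step 9 | spiro oxatitanacyclopentene from F1 and the ketone of 13 (configuration at the spiro carbon not relevant) | CC(C)O[Ti]1(OC(C)C)OC2(C[C@H](O[Si](C)(C)C(C)(C)C)[C@@]2(C)OC(=O)c2c(C)cc(O[Si](C)(C)C(C)(C)C)cc2OC)C(CO[Si](C)(C)C(C)(C)C)=C1C#C[Si](C(C)C)(C(C)C)C(C)C
F3 | step 9 | (1R,2S)-2-(tert-butyldimethylsilyloxy)-4-hydroxy-4-[(Z)-1-(tert-butyldimethylsilyloxy)-3-iodo-5-(triisopropylsilyl)pent-2-en-4-yn-2-yl]-1-methylcyclobutyl 4-(tert-butyldimethylsilyloxy)-2-methoxy-6-methylbenzoate (configuration at the carbinol carbon not relevant) | OC1(/C(CO[Si](C)(C)C(C)(C)C)=C(\I)C#C[Si](C(C)C)(C(C)C)C(C)C)C[C@H](O[Si](C)(C)C(C)(C)C)[C@@]1(C)OC(=O)c1c(C)cc(O[Si](C)(C)C(C)(C)C)cc1OC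
F4 | step 6 | 1-(dimethylamino)-1-oxopropan-2-yl 4-(tert-butyldimethylsilyloxy)-2-methoxy-6-methylbenzoate (racemic) | CC(OC(=O)c1c(C)cc(O[Si](C)(C)C(C)(C)C)cc1OC)C(=O)N(C)C
F5 | step 6 | N-[2-{[4-(tert-butyldimethylsilyloxy)-2-methoxy-6-methylbenzoyl]oxy}prop-1-en-1-ylidene]-N-methylmethanaminium triflate (keteniminium salt) | CC(OC(=O)c1c(C)cc(O[Si](C)(C)C(C)(C)C)cc1OC)=C=[N+](C)C.[O-]S(=O)(=O)C(F)(F)F
F6 | step 6 | dimethyliminium triflate of 12 (C=N+Me2 in place of C=O; racemic, relative configuration as in 12, one enantiomer drawn) | C[N+](C)=C1C[C@H](O[Si](C)(C)C(C)(C)C)[C@@]1(C)OC(=O)c1c(C)cc(O[Si](C)(C)C(C)(C)C)cc1OC.[O-]S(=O)(=O)C(F)(F)F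
F7 | step 13 | (1R,6S)-3-formyl-6-hydroxy-1-methyl-2-oxo-4-[(E)-pent-3-en-1-yn-1-yl]cyclohex-3-en-1-yl 4-hydroxy-2-methoxy-6-methylbenzoate | O=CC1=C(C#C/C=C/C)C[C@H](O)[C@@](C)(OC(=O)c2c(C)cc(O)cc2OC)C1=O
F8 | step 13 | (6S,7R)-6-hydroxy-7-[(4-hydroxy-2-methoxy-6-methylbenzoyl)oxy]-7-methyl-8-oxo-3-[(E)-prop-1-en-1-yl]-5,6,7,8-tetrahydroisochromenylium trifluoroacetate | C/C=C/C1=CC2=C(C=[O+]1)C(=O)[C@](C)(OC(=O)c1c(C)cc(O)cc1OC)[C@@H](O)C2.[O-]C(=O)C(F)(F)F
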